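**Strategy.** The route reads the butenolide as a latent trans‑3,4‑disubstituted γ‑butyrolactone. Its β‑carbon is bonded to the side‑chain‑bearing CH of the eight‑membered ring and its α‑carbon to the cyclopropane CH. One three‑component operation makes both of these bonds and sets four stereocentres: Michael addition of the SAMP‑hydrazone azaenolate of (R)‑citronellal to 2(5H)‑furanone, then aldol trapping of the lactone enolate with crotonaldehyde. The adduct holds all but one carbon of the eight‑membered ring. Alkyne homologation, cycloisomerization to a 2‑methylene‑6‑propenyltetrahydropyran and Claisen ring expansion give the cyclooctenone. Directed cyclopropanation, dehydrogenation, acetylation and a singlet‑oxygen ene reaction finish the target.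

Key step: step 2

Remark: the hydroxy aldehyde formed on hydrazone cleavage is drawn open‑chain; it should rest mainly as its six‑membered lactol and react through the open form. All four building blocks and the diazophosphonate of step 4 are commercial.

Step 1
Reactants: 1 (R)-citronellal; 2 SAMP
Product: 3 (E)-SAMP hydrazone of (R)-citronellal
Conditions: CH2Cl2, MgSO4, 0 °C to rt
Reagents that add atoms: none
Why: Condensation of the aldehyde with the N‑amino group (hydrazone formation) should give the (E)‑hydrazone, installing the auxiliary without touching the existing stereocentre.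

Step 2
Reactants: 3 (E)-SAMP hydrazone of (R)-citronellal; 4 2(5H)-furanone; 5 (E)-crotonaldehyde
Product: 8 SAMP hydrazone of (2S,3R)-2-[(3S,4R)-4-[(1R,2E)-1-hydroxybut-2-enyl]-5-oxotetrahydrofuran-3-yl]-3,7-dimethyloct-6-enal, via lithium azaenolate 6 (not isolated), via lithium lactone enolate 7 (not isolated)
Conditions: LiN(i-Pr)2, THF, 0 °C; then 4, −78 °C; then 5, −78 °C; aq NH4Cl
Reagents that add atoms: none
Why: Deprotonation of 3 gives the chelated E(C=C) azaenolate 6, which adds 1,4 to 4; the resulting lactone enolate 7 is trapped by 1,2‑addition to 5, so the step is a three‑component tandem Michael/aldol coupling on a butenolide, a known reaction type. No ring is closed; the lactone ring is taken over from 4. The stereocentre next to the C=N carbon is set by the SAMP auxiliary (attack on the azaenolate face remote from the methoxymethylpyrrolidine, the sense known from SAMP alkylations, expected S). The lactone β‑carbon is set by relative topicity in an open synclinal transition state, with the azaenolate over the furanone ring and its vinylic H between the two ring arms (syn adduct); the lactone α‑carbon is set anti to the new β‑substituent (trans lactone); the carbinol is set by a Zimmerman–Traxler chair of the ring‑fixed E(O) enolate with the propenyl group equatorial (anti aldol). The step needs 1,4‑ over 1,2‑addition to 4 and C–C bond formation over proton transfer from the γ‑CH2 of 4, which the soft azaenolate at −78 °C should secure, and 1,2‑addition to the enal 5, the kinetic mode for a lithium enolate.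

Step 3
Reactants: 8 SAMP hydrazone of the Michael/aldol adduct
Product: 9 (2S,3R)-2-[(3S,4R)-4-[(1R,2E)-1-hydroxybut-2-enyl]-5-oxotetrahydrofuran-3-yl]-3,7-dimethyloct-6-enal
Conditions: saturated aq oxalic acid, Et2O, rt
Reagents that add atoms: water, O
Why: Mild two‑phase acidic hydrolysis of the hydrazone should release the aldehyde without epimerizing its α‑stereocentre and return the auxiliary to the aqueous phase.

Step 4
Reactants: 9 hydroxy aldehyde (lactol)
Product: 10 (3R,4S)-4-[(3S,4R)-4,8-dimethylnon-7-en-1-yn-3-yl]-3-[(1R,2E)-1-hydroxybut-2-enyl]dihydrofuran-2(3H)-one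
Conditions: dimethyl (1-diazo-2-oxopropyl)phosphonate, K2CO3, MeOH, 0 °C to rt
Reagents that add atoms: dimethyl (1-diazo-2-oxopropyl)phosphonate, COP(=O)(OC)C(=[N+]=[N-])C(C)=O
Why: Seyferth–Gilbert homologation (Ohira–Bestmann variant) should convert the aldehyde, drawn from the lactol equilibrium, into the terminal alkyne with one added carbon and no new stereocentre.

Step 5
Reactants: 10 alkynol
Product: 12 trans-lactone-fused (Z)-cyclooct-5-enone, via exocyclic enol ether 11 (not isolated)
Conditions: AuCl (5 mol %), K2CO3 (10 mol %), MeCN, rt; filtration through basic alumina; toluene, 150 °C, sealed tube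
Reagents that add atoms: none
Why: 6‑exo‑dig hydroalkoxylation of the alkynol should give the 2‑methylene‑6‑propenyltetrahydropyran 11, whose Claisen ring expansion through a chair‑like transition state (propenyl axial on the pyran chair, all other substituents equatorial, E‑methyl pseudo‑equatorial) should transfer the carbinol configuration to the new methyl‑bearing stereocentre and give the (Z)‑cyclooctenone.

Step 6
Reactants: 12 cyclooctenone
Product: 13 (1R)-cyclooctenol with hydroxyl cis to the side chain
Conditions: LiBH(s-Bu)3, THF, −78 °C; aq NH4Cl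
Reagents that add atoms: none
Why: Diastereoselective ketone reduction by the bulky hydride should occur from the face opposite the adjacent side chain, as with 2‑alkylcycloalkanones, giving the cis alcohol while leaving the lactone intact at −78 °C.

Step 7
Reactants: 13 cyclooctenol
Product: 14 cyclopropyl alcohol
Conditions: Et2Zn, CH2I2, CH2Cl2, −10 to 0 °C; aq NH4Cl
Reagents that add atoms: diiodomethane, ICI
Why: In this hydroxyl‑directed Simmons–Smith cyclopropanation (Furukawa variant) the zinc alkoxide should deliver the carbenoid across the ring to the cis‑alkene on the face syn to the hydroxyl and anti to the allylic methyl, faster than to the undirected trisubstituted side‑chain alkene.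

Step 8
Reactants: 14 cyclopropyl alcohol
Product: 17 hydroxy butenolide, via selenide 15 (not isolated), via selenoxide 16 (not isolated)
Conditions: LiN(i-Pr)2 (2.2 equiv), THF, −78 °C; PhSeBr, −78 °C; then AcOH, 30% H2O2, 0 °C to rt
Reagents that add atoms: none
Why: The lactone enolate (formed beside the alkoxide) should be selenenylated at the α‑carbon anti to the neighbouring ring substituent, and the derived selenoxide should undergo syn elimination toward the only non‑cyclopropyl β‑hydrogen to give the butenolide (selenoxide elimination).

Step 9
Reactants: 17 hydroxy butenolide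
Product: 18 acetate (the acetoxycrenulide structure)
Conditions: Ac2O, pyridine, DMAP (cat.), CH2Cl2, rt
Reagents that add atoms: acetic anhydride, CC(=O)OC(C)=O
Why: DMAP‑catalysed acylation of the secondary alcohol should proceed with retention and create no new stereocentre.

Step 10
Reactants: 18 acetate
Product: 19 CNP0205234.1
Conditions: O2, visible light, tetraphenylporphyrin (cat.), CH2Cl2, 0 °C
Reagents that add atoms: dioxygen, O=O
Why: In the Schenck ene reaction, singlet oxygen should abstract an allylic CH2 hydrogen of the trisubstituted side‑chain alkene, placing the hydroperoxide on the tertiary carbon and shifting the alkene to the E‑disubstituted position; the electron‑poor butenolide alkene should not react, and the regioisomeric secondary hydroperoxide expected alongside is to be removed by chromatography.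

**Compound list**

1 | (R)-citronellal, (R)-3,7-dimethyloct-6-enal | O=CC[C@H](C)CCC=C(C)C | starting material
2 | SAMP, (S)-1-amino-2-(methoxymethyl)pyrrolidine | COC[C@@H]1CCCN1N | starting material
3 | (E)-SAMP hydrazone of (R)-citronellal | COC[C@@H]1CCCN1/N=C/C[C@H](C)CCC=C(C)C | intermediate
4 | 2(5H)-furanone | O=C1OCC=C1 | starting material
5 | (E)-crotonaldehyde | C/C=C/C=O | starting material
6 | lithium azaenolate of 3 (E at C=C) | [Li+].COC[C@@H]1CCCN1[N-]/C=C/[C@H](C)CCC=C(C)C | intermediate
7 | lithium enolate of the Michael adduct (β-substituted γ-butyrolactone enolate) | [Li+].COC[C@@H]1CCCN1/N=C/[C@@H]([C@H](C)CCC=C(C)C)[C@@H]2COC([O-])=C2 | intermediate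
8 | SAMP hydrazone of (2S,3R)-2-[(3S,4R)-4-[(1R,2E)-1-hydroxybut-2-enyl]-5-oxotetrahydrofuran-3-yl]-3,7-dimethyloct-6-enal | COC[C@@H]1CCCN1/N=C/[C@@H]([C@H](C)CCC=C(C)C)[C@@H]2COC(=O)[C@H]2[C@H](O)/C=C/C | intermediate
9 | (2S,3R)-2-[(3S,4R)-4-[(1R,2E)-1-hydroxybut-2-enyl]-5-oxotetrahydrofuran-3-yl]-3,7-dimethyloct-6-enal (open-chain form of the lactol) | O=C[C@@H]([C@H](C)CCC=C(C)C)[C@@H]1COC(=O)[C@H]1[C@H](O)/C=C/C | intermediate
10 | (3R,4S)-4-[(3S,4R)-4,8-dimethylnon-7-en-1-yn-3-yl]-3-[(1R,2E)-1-hydroxybut-2-enyl]dihydrofuran-2(3H)-one | C#C[C@@H]([C@H](C)CCC=C(C)C)[C@@H]1COC(=O)[C@H]1[C@H](O)/C=C/C | intermediate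
11 | exocyclic enol ether: 2-methylidene-6-[(E)-prop-1-enyl]tetrahydropyran with the (R)-6-methylhept-5-en-2-yl group at C-3 and the γ-lactone trans-fused at C-4/C-5 (C-4–CH2–O–C(=O)–C-5) | C=C1O[C@H](/C=C/C)[C@@H]2C(=O)OC[C@H]2[C@@H]1[C@H](C)CCC=C(C)C | intermediate
12 | (Z)-cyclooct-5-en-1-one with (S)-C-2 bearing the (R)-6-methylhept-5-en-2-yl group, (R)-C-7 bearing methyl and the γ-lactone trans-fused at C-3/C-4 (C-3–CH2–O–C(=O)–C-4) | O=C1C[C@@H](C)/C=C\[C@@H]2C(=O)OC[C@H]2[C@@H]1[C@H](C)CCC=C(C)C | intermediate
13 | (1R)-alcohol of 12, hydroxyl cis to the C-2 side chain | O[C@@H]1C[C@@H](C)/C=C\[C@@H]2C(=O)OC[C@H]2[C@@H]1[C@H](C)CCC=C(C)C | intermediate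
14 | cyclopropyl alcohol: 13 with CH2 added across the ring alkene on the hydroxyl face (cis-fused bicyclo[6.1.0]nonane) | O[C@@H]1C[C@@H](C)[C@@H]2C[C@@H]2[C@@H]3C(=O)OC[C@H]3[C@@H]1[C@H](C)CCC=C(C)C | intermediate
15 | α-phenylselanyl lactone of 14 (selenium on the lactone α-carbon, cis to the β-hydrogen) | O[C@@H]1C[C@@H](C)[C@@H]2C[C@@H]2[C@@]3([Se]c4ccccc4)C(=O)OC[C@H]3[C@@H]1[C@H](C)CCC=C(C)C | intermediate
16 | selenoxide of 15 (mixture at selenium) | O[C@@H]1C[C@@H](C)[C@@H]2C[C@@H]2[C@@]3([Se](=O)c4ccccc4)C(=O)OC[C@H]3[C@@H]1[C@H](C)CCC=C(C)C | intermediate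
17 | hydroxy butenolide (deacetyl compound of 18) | O[C@@H]1C[C@@H](C)[C@@H]2C[C@@H]2C3=C(COC3=O)[C@@H]1[C@H](C)CCC=C(C)C | intermediate
18 | acetate of 17 with the 6-methylhept-5-en-2-yl side chain (the acetoxycrenulide structure) | CC(=O)O[C@@H]1C[C@@H](C)[C@@H]2C[C@@H]2C3=C(COC3=O)[C@@H]1[C@H](C)CCC=C(C)C | intermediate
19 | CNP0205234.1, the tertiary (E)-allylic hydroperoxide | CC(=O)O[C@@H]1C[C@@H](C)[C@@H]2C[C@@H]2C2=C(COC2=O)[C@@H]1[C@H](C)C/C=C/C(C)(C)OO | target

**Total step count:** 10. **Longest linear sequence:** 10 steps (from 1).

**Steps most likely to fail**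

Step 2. The relative topicity between the azaenolate carbon and the lactone β‑carbon may be poorly controlled, or the aldol may show low anti selectivity; either error would be carried by the Claisen step into the ring methyl stereocentre. The fallback puts the acceptor face under substrate control. It sets out from 3: the azaenolate is added to (5S)-5-(d-menthyloxy)-2(5H)-furanone, O=C1C=C[C@@H](O[C@H]2C[C@@H](C)CC[C@@H]2C(C)C)O1, in place of 4. The nucleophile should enter anti to the menthyloxy group, and trapping with 5 as before should give the menthyloxy adduct F1. Treatment of F1 with NaBH4 and KOH in aqueous EtOH (lactone opening, release and reduction of the aldehyde), then acidification to about pH 4 (relactonization), should remove the acetal with loss of menthol and return the route at 8.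

Step 5. The exocyclic enol ether may isomerize into the ring, hydrolyse or form by the 7‑endo mode before it can rearrange. The fallback generates it under neutral thermal conditions by selenoxide elimination and sets out from 9. Wittig methylenation (Ph3P=CH2, THF, 0 °C) should give the alkenol F2. 6‑exo Selenoetherification with N‑(phenylseleno)phthalimide and catalytic camphorsulfonic acid should give the 2‑(phenylselanylmethyl)tetrahydropyran F3 (either configuration at the new ring carbon serves). NaIO4 oxidation should give the selenoxide F4. Heating F4 in toluene with i‑Pr2NEt at 150 °C should bring about syn elimination to 11 and its Claisen ring expansion, returning the route at 12.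

Step 7. The carbenoid may also attack the trisubstituted side‑chain alkene, or the transannular hydroxyl direction may be too weak to control the face. The fallback sets out from 12 and cyclopropanates before the reduction: diazomethane with catalytic Pd(OAc)2 in Et2O at 0 °C reacts with strained cis‑disubstituted alkenes but not with trisubstituted ones. Addition anti to the allylic methyl should give the cyclopropyl ketone F5. Reduction of F5 with LiBH(s-Bu)3 at −78 °C, as in step 6, returns the route at 14.

**Further compounds**

F1 | step 2 | menthyloxy adduct: 8 carrying a (+)-menthyloxy group on the lactone O–CH carbon, trans to the neighbouring ring substituent | COC[C@@H]1CCCN1/N=C/[C@@H]([C@H](C)CCC=C(C)C)[C@@H]2[C@@H](O[C@H]3C[C@@H](C)CC[C@@H]3C(C)C)OC(=O)[C@H]2[C@H](O)/C=C/C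
F2 | step 5 | alkenol: vinyl analogue of alkynol 10 | C=C[C@@H]([C@H](C)CCC=C(C)C)[C@@H]1COC(=O)[C@H]1[C@H](O)/C=C/C
F3 | step 5 | 2-(phenylselanylmethyl)tetrahydropyran corresponding to 11 | [Se](CC1O[C@H](/C=C/C)[C@@H]2C(=O)OC[C@H]2[C@@H]1[C@H](C)CCC=C(C)C)c3ccccc3
F4 | step 5 | selenoxide of F3 | O=[Se](CC1O[C@H](/C=C/C)[C@@H]2C(=O)OC[C@H]2[C@@H]1[C@H](C)CCC=C(C)C)c3ccccc3
F5 | step 7 | cyclopropyl ketone: 12 with CH2 added across the ring alkene | O=C1C[C@@H](C)[C@@H]2C[C@@H]2[C@@H]3C(=O)OC[C@H]3[C@@H]1[C@H](C)CCC=C(C)C
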